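## Retrosynthetic overview

1. Endgame: the 19 phenols are unmasked last from methyl ethers. The ring G–O–ring C bond comes from an Ullmann coupling at the central ring C phenol. That phenol comes from a formyl group (Baeyer–Villiger), and the two identical arm–O–ring C bonds come from a twofold SNAr on 2,6-difluoro-4-methoxybenzaldehyde.
2. Feature used: in each arm the phloroglucinol ring F hangs by its carbon F1 on B6, a ring B carbon wedged between the oxygen-bearing carbons B1 and B5. F1 is therefore traced back to a benzylic CH2 at the end of a masked 3,5-dioxohexanoate chain, so the crowded B6–F1 bond is never made by aryl–aryl coupling.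
3. Key disconnection: ring F is opened at F1–F6 to a 4-methoxy-6-(arylmethyl)-2-pyrone, built from the arylacetaldehyde and the dianion of methyl acetoacetate (aldol, oxidation, lactonisation, O-methylation).
4. The B6–CH2 bond comes from an aromatic Claisen rearrangement of the allyl ether of the ring B phenol (from syringaldehyde). The freed B1 phenol then takes ring A by Ullmann coupling.
5. Ring order: rings A, B, C and G are bought as benzenes. The pyrone ring is closed in step 10 and converted into ring F in step 12, and the finished arm is used twice.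

Key step: step 12

Assumption: the target has no stereocentre, and the two B6–F1 axes are not stereogenic because ring F is symmetric about them, so no stereocontrol is planned.

Abbreviations used in names:
- Ar = 3-(benzyloxy)-2,4-dimethoxy-6-(2,4,6-trimethoxyphenoxy)phenyl (rings A and B, bonded through B6).
- ArmO = 2,6-dimethoxy-3-(2,4,6-trimethoxyphenyl)-4-(2,4,6-trimethoxyphenoxy)phenoxy (rings A, B and F, bonded through the B4 oxygen).

## Route

Step 1
Reactants: 1 syringaldehyde
Product: 2 4-(benzyloxy)-3,5-dimethoxybenzaldehyde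
Conditions: BnBr, K2CO3, DMF, 60 °C
Reagents that add atoms: benzyl bromide, BrCc1ccccc1
Why: Williamson etherification of the only phenol installs on the future B4 oxygen the one protecting group that can later be removed beside methyl ethers.

Step 2
Reactants: 2 4-(benzyloxy)-3,5-dimethoxybenzaldehyde
Product: 4 4-(benzyloxy)-3,5-dimethoxyphenol, via aryl formate 3 (not isolated)
Conditions: mCPBA, CH2Cl2, 0 °C to rt; then K2CO3 (cat.), MeOH, rt
Reagents that add atoms: mCPBA, OOC(=O)c1cccc(Cl)c1
Why: In this Baeyer–Villiger (Dakin-type) oxidation the electron-rich aryl group migrates in preference to hydrogen, and methanolysis of the formate should free the B1 phenol.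

Step 3
Reactants: 4 4-(benzyloxy)-3,5-dimethoxyphenol; 5 allyl bromide
Product: 6 5-(allyloxy)-2-(benzyloxy)-1,3-dimethoxybenzene
Conditions: K2CO3, acetone, reflux
Reagents that add atoms: none
Why: Williamson etherification of an unhindered phenoxide with a reactive allylic halide is expected to be clean.

Step 4
Reactants: 6 5-(allyloxy)-2-(benzyloxy)-1,3-dimethoxybenzene
Product: 8 2-allyl-4-(benzyloxy)-3,5-dimethoxyphenol, via ortho-dienone 7 (not isolated)
Conditions: N,N-diethylaniline, 200 °C, argon
Reagents that add atoms: none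
Why: The aromatic Claisen rearrangement, a [3,3]-sigmatropic shift, can only reach one of two equivalent free ortho carbons because the para carbon is blocked, so after enolisation of 7 the future B6–F1 bond is in place as an aryl–CH2 bond.

Step 5
Reactants: 9 1,3,5-trimethoxybenzene
Product: 10 2-iodo-1,3,5-trimethoxybenzene
Conditions: NIS (1 equiv), MeCN, rt
Reagents that add atoms: N-iodosuccinimide, O=C1CCC(=O)N1I
Why: Electrophilic aromatic iodination at one of three equivalent activated positions should stop at the monoiodide when one equivalent of reagent is used.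

Step 6
Reactants: 8 2-allyl-4-(benzyloxy)-3,5-dimethoxyphenol; 10 2-iodo-1,3,5-trimethoxybenzene
Product: 11 4-allyl-2-(benzyloxy)-1,3-dimethoxy-5-(2,4,6-trimethoxyphenoxy)benzene
Conditions: CuI (cat.), picolinic acid (cat.), K3PO4, DMSO, 90 °C, argon
Reagents that add atoms: none
Why: This is an Ullmann diaryl ether synthesis with a ligand system suited to ortho-substituted partners, 2-halo-1,3,5-trimethoxybenzenes are the classical electrophiles for phlorethol-type ethers, and the phosphate base is too weak to move the allyl double bond into conjugation.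

Step 7
Reactants: 11 4-allyl-2-(benzyloxy)-1,3-dimethoxy-5-(2,4,6-trimethoxyphenoxy)benzene
Product: 13 Ar-acetaldehyde, via vicinal diol 12 (not isolated)
Conditions: OsO4 (cat.), NaIO4, 2,6-lutidine, dioxane/H2O, rt
Reagents that add atoms: OsO4, O=[Os](=O)(=O)=O; NaIO4, [Na+].[O-]I(=O)(=O)=O
Why: The Lemieux–Johnson cleavage (dihydroxylation, then periodate glycol cleavage) touches only the terminal alkene, whereas ozone or RuO4 would attack the electron-rich rings.

Step 8
Reactants: 13 Ar-acetaldehyde; 14 methyl acetoacetate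
Product: 16 methyl 6-Ar-5-hydroxy-3-oxohexanoate (racemic), via acetoacetate dianion 15 (not isolated)
Conditions: 14, NaH, THF, 0 °C; n-BuLi, 0 °C; then 13, −78 °C; AcOH quench
Reagents that add atoms: none
Why: The acetoacetate dianion adds in an aldol reaction through its more reactive terminal carbon faster than it enolises the aldehyde at low temperature, and the new carbinol centre forms without control as a racemate because step 9 erases it.

Step 9
Reactants: 16 methyl 6-Ar-5-hydroxy-3-oxohexanoate
Product: 17 methyl 6-Ar-3,5-dioxohexanoate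
Conditions: IBX, EtOAc, 77 °C
Reagents that add atoms: none
Why: IBX oxidation of a β-hydroxy ketone to the β-diketone is reliable, spares the active methylene groups, and avoids the active chlorine of a chlorite oxidation, which would chlorinate ring A.

Step 10
Reactants: 17 methyl 6-Ar-3,5-dioxohexanoate
Product: 18 6-(Ar-methyl)-4-hydroxy-2H-pyran-2-one
Conditions: DBU, toluene, 90 °C; then 1 M HCl wash
Reagents that add atoms: none
Why: In this base-induced lactonisation of a 3,5-dioxo ester the enol oxygen of the C5 ketone attacks the ester in a 6-exo-trig closure, driven by formation of the stabilised 4-hydroxy-2-pyrone anion.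

Step 11
Reactants: 18 6-(Ar-methyl)-4-hydroxy-2H-pyran-2-one
Product: 19 6-(Ar-methyl)-4-methoxy-2H-pyran-2-one
Conditions: Me2SO4, K2CO3, acetone, reflux
Reagents that add atoms: dimethyl sulfate, COS(=O)(=O)OC
Why: O-Methylation of the vinylogous acid under these conditions is the standard way to 4-methoxy-2-pyrones rather than the isomeric 2-methoxy-4-pyrones.

Step 12
Reactants: 19 6-(Ar-methyl)-4-methoxy-2H-pyran-2-one
Product: 22 2-Ar-5-methoxybenzene-1,3-diol (arm carrying the new ring F), via opened keto ester 20 (not isolated), via cyclohexenedione 21 (not isolated)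
Conditions: NaOMe (4 equiv), dry MeOH, sealed tube, 120 °C, argon; then 1 M HCl
Reagents that add atoms: none
Why: Methoxide adds to the lactone carbonyl of 19 and the ring opens to keto ester 20, in which the ester and the ketone arm remain cis on the enol-ether double bond because they were neighbours in the pyrone ring. Reversible deprotonation of the benzylic CH2 next to the ketone gives the enolate that attacks the ester carbonyl, a Claisen (Dieckmann-type) condensation that forms F1–F6 and closes ring F in the 6-(enolendo)-exo-trig mode; loss of methoxide gives 21, which enolises to the aromatic resorcinol 22. The closest known reactions are the sodium methoxide-induced recyclisation of 4-methoxy-6-methyl-2-pyrone to phloroglucinol monomethyl ether and the Claisen cyclisation of 3,5-dioxo esters, and here the reacting carbon is benzylic and therefore more acidic than in the parent case. No stereocentre is formed, and the new B6–F1 axis is not stereogenic because ring F is symmetric about it. The step needs C-acylation to win over relactonisation and over the second carbanion site: the CH2 between enol ether and ketone could only close a four-membered ring, and relactonisation and every methoxide exchange at ester or enol ether are reversible or degenerate in NaOMe/MeOH, whereas aromatisation and twofold deprotonation of 22 are not, which is why more than two equivalents of base are used. The 4-methoxy group keeps the central carbonyl masked, so the unreactive polyanion of a free triketide cannot form.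

Step 13
Reactants: 22 2-Ar-5-methoxybenzene-1,3-diol
Product: 23 2-(benzyloxy)-1,3-dimethoxy-4-(2,4,6-trimethoxyphenyl)-5-(2,4,6-trimethoxyphenoxy)benzene
Conditions: MeI (excess), K2CO3, DMF, 40 °C
Reagents that add atoms: iodomethane, CI
Why: Williamson methylation of both ring F phenols with a small electrophile should tolerate the neighbouring biaryl bond and makes ring F uniform with ring A.

Step 14
Reactants: 23 2-(benzyloxy)-1,3-dimethoxy-4-(2,4,6-trimethoxyphenyl)-5-(2,4,6-trimethoxyphenoxy)benzene
Product: 24 2,6-dimethoxy-3-(2,4,6-trimethoxyphenyl)-4-(2,4,6-trimethoxyphenoxy)phenol (arm phenol, ArmO–H)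
Conditions: H2 (1 atm), Pd/C, EtOAc/MeOH, rt
Reagents that add atoms: none
Why: Catalytic hydrogenolysis cleaves only the benzyl ether, since no halogen or other reducible group is present at this stage.

Step 15
Reactants: 24 arm phenol (two equivalents); 25 2,6-difluoro-4-methoxybenzaldehyde
Product: 27 4-methoxy-2,6-bis(ArmO)benzaldehyde, via monoether 26 (not isolated)
Conditions: Cs2CO3, DMSO, 110 °C, argon
Reagents that add atoms: none
Why: In this twofold SNAr (addition–elimination) each fluorine is ortho to the formyl group that stabilises the Meisenheimer adduct, the methoxy group is meta to both reacting carbons, and each reacting carbon has a hydrogen on its other side so the 2,6-dimethoxyphenoxide can approach.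

Step 16
Reactants: 27 4-methoxy-2,6-bis(ArmO)benzaldehyde
Product: 29 4-methoxy-2,6-bis(ArmO)phenol, via aryl formate 28 (not isolated)
Conditions: mCPBA (1.2 equiv), CH2Cl2, 0 °C; then K2CO3 (cat.), MeOH/THF, rt
Reagents that add atoms: mCPBA, OOC(=O)c1cccc(Cl)c1
Why: In this Baeyer–Villiger oxidation the ring C carbon bearing two ortho oxygens and one para oxygen migrates readily, so a small excess of peracid at low temperature should be consumed by the aldehyde before it can hydroxylate the trimethoxyaryl rings.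

Step 17
Reactants: 30 2-chloro-1,3-dimethoxybenzene
Product: 31 2-(4-chloro-3,5-dimethoxyphenyl)-4,4,5,5-tetramethyl-1,3,2-dioxaborolane
Conditions: [Ir(OMe)(cod)]2 (cat.), dtbpy (cat.), B2pin2 (1 equiv), THF, 80 °C
Reagents that add atoms: bis(pinacolato)diboron, CC1(C)OB(OC1(C)C)B1OC(C)(C)C(C)(C)O1
Why: Iridium-catalysed C–H borylation is sterically controlled and should strike only C5, the one C–H bond without an ortho substituent, while the aryl chloride is tolerated.

Step 18
Reactants: 31 2-(4-chloro-3,5-dimethoxyphenyl)-4,4,5,5-tetramethyl-1,3,2-dioxaborolane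
Product: 32 2-chloro-5-iodo-1,3-dimethoxybenzene
Conditions: CuI (cat.), 1,10-phenanthroline (cat.), KI, MeOH/H2O, air, 80 °C
Reagents that add atoms: potassium iodide, [K+].[I-]
Why: Copper-catalysed iododeboronation runs through boron-to-copper transmetalation, so iodine enters only at the carbon that carried boron and not at the activated C–H positions.

Step 19
Reactants: 29 4-methoxy-2,6-bis(ArmO)phenol; 32 2-chloro-5-iodo-1,3-dimethoxybenzene
Product: 33 2-(4-chloro-3,5-dimethoxyphenoxy)-5-methoxy-1,3-bis(ArmO)benzene (nonadecamethyl ether of the target)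
Conditions: CuI (cat.), picolinic acid (cat.), K3PO4, DMSO, 90 °C, argon, 32 in excess
Reagents that add atoms: none
Why: This Ullmann diaryl ether synthesis pairs a 2,6-disubstituted phenol with an aryl iodide that has no ortho substituent, a combination this catalyst is known to handle, and the C–I bond reacts while the C–Cl bond stays inert.

Step 20
Reactants: 33 nonadecamethyl ether
Product: 34 CNP0275555.0 (target)
Conditions: BBr3 (about 60 equiv), CH2Cl2, −78 °C to rt, argon; then H2O, 0 °C; reversed-phase chromatography under argon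
Reagents that add atoms: none
Why: Lewis acid cleavage of aryl methyl ethers with a large excess of BBr3 treats the 19 sites as independent events and leaves diaryl ethers, biaryl bonds and the aryl chloride untouched.

## Compound list

1 | syringaldehyde (4-hydroxy-3,5-dimethoxybenzaldehyde) | COc1cc(C=O)cc(OC)c1O | starting material
2 | 4-(benzyloxy)-3,5-dimethoxybenzaldehyde | COc1cc(C=O)cc(OC)c1OCc1ccccc1 | intermediate
3 | 4-(benzyloxy)-3,5-dimethoxyphenyl formate (not isolated) | COc1cc(OC=O)cc(OC)c1OCc1ccccc1 | intermediate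
4 | 4-(benzyloxy)-3,5-dimethoxyphenol (ring B phenol) | COc1cc(O)cc(OC)c1OCc1ccccc1 | intermediate
5 | allyl bromide | C=CCBr | starting material
6 | 5-(allyloxy)-2-(benzyloxy)-1,3-dimethoxybenzene | C=CCOc1cc(OC)c(OCc2ccccc2)c(OC)c1 | intermediate
7 | 6-allyl-4-(benzyloxy)-3,5-dimethoxycyclohexa-2,4-dien-1-one (racemic, not isolated) | C=CCC1C(=O)C=C(OC)C(OCc2ccccc2)=C1OC | intermediate
8 | 2-allyl-4-(benzyloxy)-3,5-dimethoxyphenol | C=CCc1c(O)cc(OC)c(OCc2ccccc2)c1OC | intermediate
9 | 1,3,5-trimethoxybenzene | COc1cc(OC)cc(OC)c1 | starting material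
10 | 2-iodo-1,3,5-trimethoxybenzene | COc1cc(OC)c(I)c(OC)c1 | intermediate
11 | 4-allyl-2-(benzyloxy)-1,3-dimethoxy-5-(2,4,6-trimethoxyphenoxy)benzene | C=CCc1c(Oc2c(OC)cc(OC)cc2OC)cc(OC)c(OCc2ccccc2)c1OC | intermediate
12 | 3-[3-(benzyloxy)-2,4-dimethoxy-6-(2,4,6-trimethoxyphenoxy)phenyl]propane-1,2-diol (racemic, not isolated) | OCC(O)Cc1c(Oc2c(OC)cc(OC)cc2OC)cc(OC)c(OCc2ccccc2)c1OC | intermediate
13 | [3-(benzyloxy)-2,4-dimethoxy-6-(2,4,6-trimethoxyphenoxy)phenyl]acetaldehyde | O=CCc1c(Oc2c(OC)cc(OC)cc2OC)cc(OC)c(OCc2ccccc2)c1OC | intermediate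
14 | methyl acetoacetate | COC(=O)CC(C)=O | starting material
15 | sodium lithium dianion of methyl acetoacetate (not isolated) | [Na+].[Li+].[CH2-]C(=O)[CH-]C(=O)OC | intermediate
16 | methyl 6-[3-(benzyloxy)-2,4-dimethoxy-6-(2,4,6-trimethoxyphenoxy)phenyl]-5-hydroxy-3-oxohexanoate (racemic) | COC(=O)CC(=O)CC(O)Cc1c(Oc2c(OC)cc(OC)cc2OC)cc(OC)c(OCc2ccccc2)c1OC | intermediate
17 | methyl 6-[3-(benzyloxy)-2,4-dimethoxy-6-(2,4,6-trimethoxyphenoxy)phenyl]-3,5-dioxohexanoate | COC(=O)CC(=O)CC(=O)Cc1c(Oc2c(OC)cc(OC)cc2OC)cc(OC)c(OCc2ccccc2)c1OC | intermediate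
18 | 6-{[3-(benzyloxy)-2,4-dimethoxy-6-(2,4,6-trimethoxyphenoxy)phenyl]methyl}-4-hydroxy-2H-pyran-2-one | OC1=CC(=O)OC(Cc2c(Oc3c(OC)cc(OC)cc3OC)cc(OC)c(OCc3ccccc3)c2OC)=C1 | intermediate
19 | 6-{[3-(benzyloxy)-2,4-dimethoxy-6-(2,4,6-trimethoxyphenoxy)phenyl]methyl}-4-methoxy-2H-pyran-2-one (key-step precursor) | COC1=CC(=O)OC(Cc2c(Oc3c(OC)cc(OC)cc3OC)cc(OC)c(OCc3ccccc3)c2OC)=C1 | intermediate
20 | methyl (2E)-6-[3-(benzyloxy)-2,4-dimethoxy-6-(2,4,6-trimethoxyphenoxy)phenyl]-3-methoxy-5-oxohex-2-enoate, ester and ketone arm cis (not isolated) | COC(=O)/C=C(/OC)CC(=O)Cc1c(Oc2c(OC)cc(OC)cc2OC)cc(OC)c(OCc2ccccc2)c1OC | intermediate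
21 | 2-[3-(benzyloxy)-2,4-dimethoxy-6-(2,4,6-trimethoxyphenoxy)phenyl]-5-methoxycyclohex-4-ene-1,3-dione (racemic, not isolated) | COC1=CC(=O)C(C(=O)C1)c1c(Oc2c(OC)cc(OC)cc2OC)cc(OC)c(OCc2ccccc2)c1OC | intermediate
22 | 2-[3-(benzyloxy)-2,4-dimethoxy-6-(2,4,6-trimethoxyphenoxy)phenyl]-5-methoxybenzene-1,3-diol (key-step product) | Oc1cc(OC)cc(O)c1-c1c(Oc2c(OC)cc(OC)cc2OC)cc(OC)c(OCc2ccccc2)c1OC | intermediate
23 | 2-(benzyloxy)-1,3-dimethoxy-4-(2,4,6-trimethoxyphenyl)-5-(2,4,6-trimethoxyphenoxy)benzene | COc1cc(OC)c(c(OC)c1)-c1c(Oc2c(OC)cc(OC)cc2OC)cc(OC)c(OCc2ccccc2)c1OC | intermediate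
24 | 2,6-dimethoxy-3-(2,4,6-trimethoxyphenyl)-4-(2,4,6-trimethoxyphenoxy)phenol (arm phenol) | COc1cc(OC)c(c(OC)c1)-c1c(Oc2c(OC)cc(OC)cc2OC)cc(OC)c(O)c1OC | intermediate
25 | 2,6-difluoro-4-methoxybenzaldehyde (ring C) | COc1cc(F)c(C=O)c(F)c1 | starting material
26 | 2-fluoro-4-methoxy-6-[2,6-dimethoxy-3-(2,4,6-trimethoxyphenyl)-4-(2,4,6-trimethoxyphenoxy)phenoxy]benzaldehyde (not isolated) | COc1cc(F)c(C=O)c(Oc2c(OC)cc(Oc3c(OC)cc(OC)cc3OC)c(-c3c(OC)cc(OC)cc3OC)c2OC)c1 | intermediate
27 | 4-methoxy-2,6-bis[2,6-dimethoxy-3-(2,4,6-trimethoxyphenyl)-4-(2,4,6-trimethoxyphenoxy)phenoxy]benzaldehyde | COc1cc(Oc2c(OC)cc(Oc3c(OC)cc(OC)cc3OC)c(-c3c(OC)cc(OC)cc3OC)c2OC)c(C=O)c(Oc2c(OC)cc(Oc3c(OC)cc(OC)cc3OC)c(-c3c(OC)cc(OC)cc3OC)c2OC)c1 | intermediate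
28 | 4-methoxy-2,6-bis[2,6-dimethoxy-3-(2,4,6-trimethoxyphenyl)-4-(2,4,6-trimethoxyphenoxy)phenoxy]phenyl formate (not isolated) | COc1cc(Oc2c(OC)cc(Oc3c(OC)cc(OC)cc3OC)c(-c3c(OC)cc(OC)cc3OC)c2OC)c(OC=O)c(Oc2c(OC)cc(Oc3c(OC)cc(OC)cc3OC)c(-c3c(OC)cc(OC)cc3OC)c2OC)c1 | intermediate
29 | 4-methoxy-2,6-bis[2,6-dimethoxy-3-(2,4,6-trimethoxyphenyl)-4-(2,4,6-trimethoxyphenoxy)phenoxy]phenol | COc1cc(Oc2c(OC)cc(Oc3c(OC)cc(OC)cc3OC)c(-c3c(OC)cc(OC)cc3OC)c2OC)c(O)c(Oc2c(OC)cc(Oc3c(OC)cc(OC)cc3OC)c(-c3c(OC)cc(OC)cc3OC)c2OC)c1 | intermediate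
30 | 2-chloro-1,3-dimethoxybenzene (ring G) | COc1cccc(OC)c1Cl | starting material
31 | 2-(4-chloro-3,5-dimethoxyphenyl)-4,4,5,5-tetramethyl-1,3,2-dioxaborolane | COc1cc(cc(OC)c1Cl)B1OC(C)(C)C(C)(C)O1 | intermediate
32 | 2-chloro-5-iodo-1,3-dimethoxybenzene | COc1cc(I)cc(OC)c1Cl | intermediate
33 | 2-(4-chloro-3,5-dimethoxyphenoxy)-5-methoxy-1,3-bis[2,6-dimethoxy-3-(2,4,6-trimethoxyphenyl)-4-(2,4,6-trimethoxyphenoxy)phenoxy]benzene | COc1cc(Oc2c(OC)cc(Oc3c(OC)cc(OC)cc3OC)c(-c3c(OC)cc(OC)cc3OC)c2OC)c(Oc2cc(OC)c(Cl)c(OC)c2)c(Oc2c(OC)cc(Oc3c(OC)cc(OC)cc3OC)c(-c3c(OC)cc(OC)cc3OC)c2OC)c1 | intermediate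
34 | CNP0275555.0, 4-(4-chloro-3,5-dihydroxyphenoxy)-3,5-bis[2,6-dihydroxy-3-(2,4,6-trihydroxyphenyl)-4-(2,4,6-trihydroxyphenoxy)phenoxy]phenol | Oc1cc(O)c(Oc2cc(O)c(Oc3cc(O)cc(Oc4c(O)cc(Oc5c(O)cc(O)cc5O)c(-c5c(O)cc(O)cc5O)c4O)c3Oc3cc(O)c(Cl)c(O)c3)c(O)c2-c2c(O)cc(O)cc2O)c(O)c1 | target

## Step count and risks

Total step count: 20. Longest linear sequence: 17 steps (steps 1–4, 6–16, 19 and 20).

**Risk 1, step 12 (pyrone to ring F).**
- What may go wrong: attack of the crowded benzylic enolate on the ester may be slow. It could then be outrun by nucleophilic loss of the pyrone O-methyl group, by saponification from traces of water followed by decarboxylation, or by simple return to the pyrone.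
- Fallback: cross-coupling in place of ring construction, setting out from 4 and coming back at 23.
- Phenol 4 is monobrominated at one of its equivalent ortho carbons (NBS, CH2Cl2, −78 °C) to give 4-(benzyloxy)-2-bromo-3,5-dimethoxyphenol F1.
- A Suzuki–Miyaura coupling of F1 with commercial 2,4,6-trimethoxyphenylboronic acid (Pd(OAc)2, SPhos, K3PO4, toluene/H2O, 80 °C) gives 4-(benzyloxy)-3,5-dimethoxy-2-(2,4,6-trimethoxyphenyl)phenol F2.
- Ullmann coupling of F2 with iodide 10 under the conditions of step 6 attaches ring A and delivers 23.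

**Risk 2, step 6 (ring A attachment).**
- What may go wrong: the doubly ortho-substituted, electron-rich iodide may engage monovalent copper too slowly. Protodeiodination and oxidative degradation of the electron-rich phenoxide could then take over.
- Fallback: SNAr on an aldehyde-activated ring A surrogate, setting out from 8 and coming back at 11.
- Commercial 3,5-dimethoxybenzaldehyde is fluorinated with Selectfluor in MeCN to 2-fluoro-3,5-dimethoxybenzaldehyde F3.
- Phenol 8 displaces the fluoride ortho to the formyl group (K2CO3, DMSO, 110 °C) to give 2-[2-allyl-4-(benzyloxy)-3,5-dimethoxyphenoxy]-3,5-dimethoxybenzaldehyde F4.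
- A Baeyer–Villiger oxidation with H2O2 and catalytic (PhSe)2 in CH2Cl2 is chosen because it should react with the aldehyde faster than with the terminal alkene. It gives 2-[2-allyl-4-(benzyloxy)-3,5-dimethoxyphenoxy]-3,5-dimethoxyphenyl formate F5.
- Methanolysis (K2CO3 cat., MeOH) gives 2-[2-allyl-4-(benzyloxy)-3,5-dimethoxyphenoxy]-3,5-dimethoxyphenol F6, and methylation with MeI/K2CO3 gives 11.

**Risk 3, step 19 (ring G attachment).**
- What may go wrong: the phenoxide oxygen lies buried between the two arms and may fail to bind to copper. The iodide would then be consumed by reduction or homocoupling while the phenol slowly oxidises.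
- Fallback: metal-free arylation by ligand coupling at trivalent iodine, setting out from 29 and 32 and coming back at 33.
- Iodide 32 is oxidised with mCPBA and TsOH·H2O in MeCN to 2-chloro-5-[hydroxy(tosyloxy)iodo]-1,3-dimethoxybenzene F7.
- F7 is trapped in the same flask by 1,3,5-trimethoxybenzene 9 to give (4-chloro-3,5-dimethoxyphenyl)(2,4,6-trimethoxyphenyl)iodonium tosylate F8.
- Phenol 29 is deprotonated with t-BuOK in THF/toluene and warmed with F8 to 50 °C. The less electron-rich ring G should then be transferred to oxygen through the long I–O bond, which tolerates crowded phenoxides, giving 33.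

## Further compounds

F1 | step 12 | 4-(benzyloxy)-2-bromo-3,5-dimethoxyphenol | COc1cc(O)c(Br)c(OC)c1OCc1ccccc1
F2 | step 12 | 4-(benzyloxy)-3,5-dimethoxy-2-(2,4,6-trimethoxyphenyl)phenol | COc1cc(OC)c(c(OC)c1)-c1c(O)cc(OC)c(OCc2ccccc2)c1OC
F3 | step 6 | 2-fluoro-3,5-dimethoxybenzaldehyde | COc1cc(OC)c(F)c(C=O)c1
F4 | step 6 | 2-[2-allyl-4-(benzyloxy)-3,5-dimethoxyphenoxy]-3,5-dimethoxybenzaldehyde | C=CCc1c(Oc2c(C=O)cc(OC)cc2OC)cc(OC)c(OCc2ccccc2)c1OC
F5 | step 6 | 2-[2-allyl-4-(benzyloxy)-3,5-dimethoxyphenoxy]-3,5-dimethoxyphenyl formate | C=CCc1c(Oc2c(OC=O)cc(OC)cc2OC)cc(OC)c(OCc2ccccc2)c1OC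
F6 | step 6 | 2-[2-allyl-4-(benzyloxy)-3,5-dimethoxyphenoxy]-3,5-dimethoxyphenol | C=CCc1c(Oc2c(O)cc(OC)cc2OC)cc(OC)c(OCc2ccccc2)c1OC
F7 | step 19 | 2-chloro-5-[hydroxy(tosyloxy)iodo]-1,3-dimethoxybenzene | COc1cc(I(O)OS(=O)(=O)c2ccc(C)cc2)cc(OC)c1Cl
F8 | step 19 | (4-chloro-3,5-dimethoxyphenyl)(2,4,6-trimethoxyphenyl)iodonium tosylate | COc1cc([I+]c2c(OC)cc(OC)cc2OC)cc(OC)c1Cl.Cc1ccc(cc1)S(=O)(=O)[O-]
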